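**Gancaonin J (13): six-step synthesis by a double ortho-Claisen transfer of both prenyl groups from oxygen to carbon**

Ring A numbering used throughout: C1 carries the acyl group (carbonyl carbon C7), C2 and C4 the hydroxyls, C3 and C5 the prenyl groups, C6 a hydrogen.

## The problem

Gancaonin J (13) is a dihydrochalcone: ring A and ring B are joined only by an open C7(=O)–CH2–CH2 chain. There is no ring fusion and no stereocentre, so the whole difficulty lies in the substitution pattern. Ring A is pentasubstituted, and ring B carries a third phenol that must stay free of prenyl groups, so the three hydroxyls have to be told apart. Direct C-prenylation of a resorcinol ketone with a prenyl halide is expected to give mixtures of O- and C-alkylation and does not stop cleanly at the 3,5-pattern. Both prenyl groups sit ortho to free phenols: acids close them to 2,2-dimethylchromans, hydrogenation saturates them, and the electron-rich ring is easily oxidised. Every step after the prenyl groups are in place must therefore be neutral or basic and non-reducing. The enabling feature is positional: C3 is ortho to both O2 and O4, C5 is ortho to O4, C1 is blocked by the acyl group and C6 is meta to both oxygens. An allyl unit leaving O2 or O4 by a [3,3] shift can therefore settle only on C3 or C5, and a single ortho shift turns a 1,1-dimethylallyl ether into a normal prenyl group.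

## Retrosynthesis

**13 from 12.** The last cut is the ester O–C(acyl) bond on ring B. Ring B must be masked, because a free phenol there would be etherified and would prenylate its own ortho carbon. A pivalate is chosen over an ether because it can be removed by mild base at the end, where acid or hydrogenolysis would destroy the prenyl phenols. It is also the aryl ester best able to survive a Lewis acid, an amidine base, hydrogen over poisoned palladium and heat. The forward reaction is a simple methanolysis of 12.

**12 from 8.** The C3–CH2 and C5–CH2 bonds are cut together, each traced back to a C–O bond of a 1,1-dimethylallyl ether, giving the bis-ether 8.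
- This is preferred over direct C-alkylation (no site control) and over acid-mediated prenylation with the allylic alcohol (chroman formation).
- The simplification is large: both C–C bonds become ether bonds on the parent 2,4-dihydroxy ketone.
- One point of mechanism decides the design. A relay of an allyl unit from C3 to C5 by a Cope shift would invert it a second time and leave a 1,1-dimethylallyl group at C5. Each prenyl group must therefore arrive by a single ortho shift: the O2 unit at C3 and the O4 unit at C5.
- The forward reaction must make the O2 ether move first. A europium chelate between the ketone and O2 is meant to do this. The intermediate phenol 10 then has only C5 open for the O4 unit.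

**8 from 7.** The two vinyl groups are traced back to ethynyl groups. Tertiary allyl aryl ethers cannot be made by direct substitution, whereas the tertiary propargyl ethers of 7 are accessible. The forward reaction is a double semihydrogenation that must stop at the alkene.

**7 from 4 and 5.** Both aryl O–C bonds are cut, leading to the dihydroxy ketone 4 and two equivalents of 3-chloro-3-methylbut-1-yne (5). The more acidic O4 should react first (monoether 6). The hydrogen-bonded O2 needs excess reagent and is the demanding part of this step.

**4 from 2 and 3.** The C1–C7 bond is cut: acylation of resorcinol (3) with the protected acid 2 at the carbon para to one hydroxyl and ortho to the other. Making the ketone at this stage, before any prenyl group exists, lets a strong Lewis acid be used without risk to the side chains. The ketone then serves as the blocking group at C1 and as the anchor for the key step.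

**2 from 1.** The pivalate is put on phloretic acid (1) first, so that the three phenols of the later intermediates never have to be differentiated.

## Roads not taken

**Alternative 1:** Ring A would be built by benzannulation instead of being taken from resorcinol, cutting C3–C4, C1–C2 and C4–C5.
- Forward step: irradiation of the diazo ketone A2 would give a vinylketene by Wolff rearrangement. This would add the siloxyalkyne A3 in a [2+2] sense; four-electron opening of the cyclobutenone and six-electron closure of the dienylketene would give the resorcinol monosilyl ether A1.
- Merits: the positions of both prenyl groups and both oxygens are fixed by the connectivity of the partners, the conditions are neutral, and the two ring A oxygens emerge differentiated.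
- Weak points: A1 has no carbon at C1. The keto chain would have to be attached afterwards to a 2,6-diprenylresorcinol, and Friedel–Crafts or Fries conditions are exactly those under which ortho-prenyl phenols close to chromans. A2 contains a skipped diene next to a carbonyl that can slip into conjugation, and A2 and A3 each need several steps.
- Comparison: this road is better in regiochemical certainty, since nothing depends on the order of two migrations. The chosen plan sets against this a six-step sequence from three bought compounds and a ketone installed while the ring still tolerates BF3·OEt2.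

**Alternative 2:** Ring A would be formed by a Diels–Alder reaction with aromatisation, cutting C1–C2 and C5–C6.
- Forward step: the diprenyl bis(silyloxy)diene A5 would add across the terminal ynone A6. Loss of methanol and silanol on mild acidic work-up would give the ring B silyl ether A4, one fluoride deprotection from the target.
- Merits: this is the most convergent road. One step would deliver the whole skeleton with the ketone, both prenyl groups and both free ring A phenols, and the regiochemistry follows from the polarisation of the diene.
- Weak points: A5 is substituted at C2 and at its nucleophilic terminus C4. Such dienes are far less reactive than the parent, tend to give open-chain Michael products, and are hydrolytically fragile. The geometry of A5 is hard to control, and its preparation needs two separate prenylations and a double enol silylation.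
- Comparison: if the cycloaddition worked, this road would be shorter in its longest linear sequence and free of the migration-order question. The chosen plan sets against this that each of its steps belongs to a well-known reaction class on closely related substrates, whereas the reactivity of A5 is the open point on which the whole alternative rests.

**Alternative 3:** The ketone would be stitched together last, cutting C1–C7 and C7–C(alpha).
- Forward step: PdCl2(PPh3)2-catalysed coupling of the ring A iodide A8, carbon monoxide and the alkylborane A9 with K3PO4 would give the tris(methoxymethyl) ether A7.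
- Merits: the ketone forms under nearly neutral conditions, convergently, without a Lewis acid.
- Weak points: the road does not solve the prenylation problem. A8 already contains both prenyl groups, which would have to be installed by the same kind of oxygen-to-carbon transfer, followed by iodination and protection. Direct coupling without carbon monoxide insertion and beta-hydride elimination compete in the key step. Removing three methoxymethyl ethers needs acid, which threatens chroman formation at the very end.
- Comparison: its ketone-forming step is milder than the BF3·OEt2 acylation used here, and that is a real advantage. The chosen plan answers by acylating before any prenyl group exists and by ending with a basic deprotection.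

Key step: step 5

Assumption: 3-chloro-3-methylbut-1-yne (5) is bought as the source of both C5 units; it is the chloride of 2-methylbut-3-yn-2-ol and reacts through the same copper-bound propargylic electrophile as the carbonate or trifluoroacetate of that alcohol.

## Route

**Step 1**
Reactants: 1 3-(4-hydroxyphenyl)propanoic acid (phloretic acid)
Product: 2 3-[4-(2,2-dimethylpropanoyloxy)phenyl]propanoic acid
Conditions: PivCl (1.1 equiv), NaOH (2.2 equiv), H2O/THF, 0 °C; then 1 M HCl
Reagents that add atoms: pivaloyl chloride, CC(C)(C)C(Cl)=O
Why: Schotten–Baumann acylation: in aqueous base the phenoxide is far more nucleophilic than the carboxylate, so the hindered acid chloride esterifies the phenol selectively, and acidification returns the free carboxylic acid.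

**Step 2**
Reactants: 2 3-[4-(2,2-dimethylpropanoyloxy)phenyl]propanoic acid; 3 resorcinol
Product: 4 4-[3-(2,4-dihydroxyphenyl)-3-oxopropyl]phenyl pivalate
Conditions: BF3·OEt2 (neat, about 6 equiv), 85 °C; then aq. NaOAc
Reagents that add atoms: none
Why: Friedel–Crafts (Nencki-type) C-acylation of resorcinol by a carboxylic acid in BF3·OEt2; attack occurs para to one hydroxyl and ortho to the other and stops after one acyl group because the product is deactivated and held as a boron chelate until work-up, while the hindered pivalate is the aryl ester least prone to acyl transfer.

**Step 3**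
Reactants: 4 4-[3-(2,4-dihydroxyphenyl)-3-oxopropyl]phenyl pivalate; 5 3-chloro-3-methylbut-1-yne (4 equiv)
Product: 7 4-{3-[2,4-bis(2-methylbut-3-yn-2-yloxy)phenyl]-3-oxopropyl}phenyl pivalate, via 4-O-monoether 6 (not isolated)
Conditions: DBU (4 equiv), CuCl2·2H2O (1 mol %), MeCN, 0 °C to rt
Reagents that add atoms: none
Why: Copper-catalysed propargylic etherification of phenoxides with a tertiary propargylic chloride: a copper acetylide ionises to an allenylidene-type electrophile that the phenoxide captures at the tertiary carbon; the acidic O4 reacts first (6) and excess reagent with the amidine base then etherifies the hydrogen-bonded O2, as known for 2-acylphenols, while the pivalate is inert to DBU in MeCN.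

**Step 4**
Reactants: 7 4-{3-[2,4-bis(2-methylbut-3-yn-2-yloxy)phenyl]-3-oxopropyl}phenyl pivalate
Product: 8 4-{3-[2,4-bis(2-methylbut-3-en-2-yloxy)phenyl]-3-oxopropyl}phenyl pivalate
Conditions: H2 (1 atm), Pd/CaCO3 poisoned with Pb(OAc)2, quinoline, EtOAc, rt
Reagents that add atoms: none
Why: Semihydrogenation of terminal alkynes over lead-poisoned palladium stops at the vinyl stage when hydrogen uptake is followed; the aryl ketone, the aryl ester and the tertiary ethers are not touched at room temperature.

**Step 5**
Reactants: 8 4-{3-[2,4-bis(2-methylbut-3-en-2-yloxy)phenyl]-3-oxopropyl}phenyl pivalate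
Product: 12 4-{3-[2,4-dihydroxy-3,5-bis(3-methylbut-2-enyl)phenyl]-3-oxopropyl}phenyl pivalate (ring B O-pivaloyl gancaonin J), via first cyclohexadienone 9 (not isolated), via monoprenyl phenol 10 (not isolated), via second cyclohexadienone 11 (not isolated)
Conditions: Eu(fod)3 (10 mol %), PhMe, 60 °C, then 110 °C
Reagents that add atoms: none
Why: Two aromatic ortho-Claisen rearrangements in one flask, the closest known reaction type being the thermal and Eu(fod)3-promoted [3,3] shift of aryl 1,1-dimethylallyl ethers to ortho-prenylphenols in hydroxyacetophenones and flavonoids (fod = 6,6,7,7,8,8,8-heptafluoro-2,2-dimethyloctane-3,5-dionate). The europium centre is expected to bind the ketone oxygen and O2 as a chelate, so the O2 ether should rearrange first at 60 °C: a chair-like transition state joins the terminal CH2 to C3 with inversion of the allyl unit, and dienone 9 enolises to phenol 10. At 110 °C the O4 ether of 10 finds C3 occupied and can settle only at C5, giving dienone 11 and then 12; a shift to C3 would give a dienone with no hydrogen to lose, which can only revert. No ring is closed and no stereocentre remains, because the sp3 carbons of 9 and 11 are lost on enolisation. The selectivity needed is one of order and site: each unit must reach its carbon by a single ortho shift, since a Cope relay from C3 to C5 would invert the unit a second time and leave a 1,1-dimethylallyl group. The substrate secures this through the acyl group, which blocks C1 and anchors the europium next to O2, through C6 being meta to both oxygens, and through the bulk of the O2 ether, which shields C3 from the O4 unit while O2 is still etherified. Neutral conditions and moderate temperature should keep loss of the tertiary ethers as isoprene and chroman closure low, and the pivalate is inert.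

**Step 6**
Reactants: 12 4-{3-[2,4-dihydroxy-3,5-bis(3-methylbut-2-enyl)phenyl]-3-oxopropyl}phenyl pivalate
Product: 13 gancaonin J, 1-[2,4-dihydroxy-3,5-bis(3-methylbut-2-enyl)phenyl]-3-(4-hydroxyphenyl)propan-1-one
Conditions: K2CO3 (2 equiv), MeOH, 0 °C to rt; then 1 M HCl, 0 °C
Reagents that add atoms: none
Why: Base-mediated methanolysis of an aryl ester: methoxide attacks the pivaloyl carbonyl and releases the ring B phenoxide; the ketone and the prenyl groups are inert to mild base, and the ortho-prenyl phenols meet only a brief cold dilute-acid quench, with no hydrogen at any point.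

## Compound list

1 | 3-(4-hydroxyphenyl)propanoic acid (phloretic acid) | O=C(O)CCc1ccc(O)cc1 | starting material
2 | 3-[4-(2,2-dimethylpropanoyloxy)phenyl]propanoic acid | CC(C)(C)C(=O)Oc1ccc(CCC(=O)O)cc1 | intermediate
3 | resorcinol (benzene-1,3-diol) | Oc1cccc(O)c1 | starting material
4 | 4-[3-(2,4-dihydroxyphenyl)-3-oxopropyl]phenyl pivalate | CC(C)(C)C(=O)Oc1ccc(CCC(=O)c2ccc(O)cc2O)cc1 | intermediate
5 | 3-chloro-3-methylbut-1-yne | C#CC(C)(C)Cl | starting material
6 | 4-{3-[2-hydroxy-4-(2-methylbut-3-yn-2-yloxy)phenyl]-3-oxopropyl}phenyl pivalate | C#CC(C)(C)Oc1ccc(C(=O)CCc2ccc(OC(=O)C(C)(C)C)cc2)c(O)c1 | intermediate (not isolated)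
7 | 4-{3-[2,4-bis(2-methylbut-3-yn-2-yloxy)phenyl]-3-oxopropyl}phenyl pivalate | C#CC(C)(C)Oc1ccc(C(=O)CCc2ccc(OC(=O)C(C)(C)C)cc2)c(OC(C)(C)C#C)c1 | intermediate
8 | 4-{3-[2,4-bis(2-methylbut-3-en-2-yloxy)phenyl]-3-oxopropyl}phenyl pivalate | C=CC(C)(C)Oc1ccc(C(=O)CCc2ccc(OC(=O)C(C)(C)C)cc2)c(OC(C)(C)C=C)c1 | intermediate
9 | 4-{3-[5-(3-methylbut-2-enyl)-4-(2-methylbut-3-en-2-yloxy)-6-oxocyclohexa-1,3-dien-1-yl]-3-oxopropyl}phenyl pivalate (racemic at the sp3 ring carbon) | C=CC(C)(C)OC1=CC=C(C(=O)CCc2ccc(OC(=O)C(C)(C)C)cc2)C(=O)C1CC=C(C)C | intermediate (not isolated)
10 | 4-{3-[2-hydroxy-3-(3-methylbut-2-enyl)-4-(2-methylbut-3-en-2-yloxy)phenyl]-3-oxopropyl}phenyl pivalate | C=CC(C)(C)Oc1ccc(C(=O)CCc2ccc(OC(=O)C(C)(C)C)cc2)c(O)c1CC=C(C)C | intermediate (not isolated)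
11 | 4-{3-[6-hydroxy-3,5-bis(3-methylbut-2-enyl)-4-oxocyclohexa-1,5-dien-1-yl]-3-oxopropyl}phenyl pivalate (racemic at the sp3 ring carbon) | CC(C)=CCC1C=C(C(=O)CCc2ccc(OC(=O)C(C)(C)C)cc2)C(O)=C(CC=C(C)C)C1=O | intermediate (not isolated)
12 | 4-{3-[2,4-dihydroxy-3,5-bis(3-methylbut-2-enyl)phenyl]-3-oxopropyl}phenyl pivalate | CC(C)=CCc1cc(C(=O)CCc2ccc(OC(=O)C(C)(C)C)cc2)c(O)c(CC=C(C)C)c1O | intermediate
13 | gancaonin J, 1-[2,4-dihydroxy-3,5-bis(3-methylbut-2-enyl)phenyl]-3-(4-hydroxyphenyl)propan-1-one | CC(C)=CCc1cc(C(=O)CCc2ccc(O)cc2)c(O)c(CC=C(C)C)c1O | target

## Step count and least certain steps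

Total step count: 6. Longest linear sequence: 6 steps (1 to 13); resorcinol 3 enters at step 2 and the chloride 5 at step 3.

**Step 5 (key step).**
- What may go wrong: the O4 unit may shift to C3 before the O2 ether has moved. The O2 unit is then left without a free ortho carbon and is either lost as isoprene or relayed to C5 with a second inversion. The Lewis acid may also ionise the tertiary ethers, and the new ortho-prenyl phenols may close to chromans.
- Fallback: deliver both prenyl groups from O4 in two separate ortho shifts, so that O2 is never etherified. The fallback sets out from 4.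
  - Step 3 is run with one equivalent of 5 and the monoether 6 is isolated.
  - Semihydrogenation as in step 4 gives 4-{3-[2-hydroxy-4-(2-methylbut-3-en-2-yloxy)phenyl]-3-oxopropyl}phenyl pivalate F1.
  - Heating in toluene should give 4-{3-[2,4-dihydroxy-3-(3-methylbut-2-enyl)phenyl]-3-oxopropyl}phenyl pivalate F2. The hydrogen-bonded 2-hydroxy ketone is known to direct this shift to C3.
  - The free O4 is etherified again with 5 (DBU, CuCl2·2H2O) to 4-{3-[2-hydroxy-3-(3-methylbut-2-enyl)-4-(2-methylbut-3-yn-2-yloxy)phenyl]-3-oxopropyl}phenyl pivalate F3.
  - Semihydrogenation gives 10, where the fallback comes back to the route; heating 10 gives 12, since C5 is the only free ortho carbon.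

**Step 3.**
- What may go wrong: etherification may stall at the hydrogen-bonded O2, so that the reaction stops at the monoether stage or needs forcing that endangers the ester.
- Fallback: make the tertiary allyl ethers directly by palladium-catalysed allylic etherification. The fallback sets out from 4 and returns at 8, leaving out 7 and step 4.
  - tert-Butyl 2-methylbut-3-en-2-yl carbonate F4 is made from 2-methylbut-3-en-2-ol and di-tert-butyl dicarbonate.
  - F4 and Pd(PPh3)4 in THF at 0 °C generate a 1,1-dimethylallyl palladium cation together with tert-butoxide. The phenoxides attack the more substituted terminus.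
  - This also removes the risk of over-reduction in the semihydrogenation.

**Step 2.**
- What may go wrong: the Lewis acid may cleave the pivalate or transfer it to resorcinol at 85 °C, or the water formed may hydrolyse it.
- Fallback: protect ring B after the acylation, using the order of acidity of the three phenols. The fallback sets out from 1 and 3.
  - BF3·OEt2 acylation with the free acid 1 gives 1-(2,4-dihydroxyphenyl)-3-(4-hydroxyphenyl)propan-1-one (davidigenin) F5.
  - One equivalent of 5 and DBU with CuCl2·2H2O etherifies the most acidic hydroxyl, para to the ketone, giving 1-[2-hydroxy-4-(2-methylbut-3-yn-2-yloxy)phenyl]-3-(4-hydroxyphenyl)propan-1-one F6.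
  - PivCl and Et3N in CH2Cl2 at 0 °C then acylate the ring B phenol in preference to the hydrogen-bonded one. This gives 6, where the fallback comes back to the route; the second half of step 3 carries 6 on to 7.

## Further compounds

F1 | step 5 | 4-{3-[2-hydroxy-4-(2-methylbut-3-en-2-yloxy)phenyl]-3-oxopropyl}phenyl pivalate | C=CC(C)(C)Oc1ccc(C(=O)CCc2ccc(OC(=O)C(C)(C)C)cc2)c(O)c1
F2 | step 5 | 4-{3-[2,4-dihydroxy-3-(3-methylbut-2-enyl)phenyl]-3-oxopropyl}phenyl pivalate | CC(C)=CCc1c(O)ccc(C(=O)CCc2ccc(OC(=O)C(C)(C)C)cc2)c1O
F3 | step 5 | 4-{3-[2-hydroxy-3-(3-methylbut-2-enyl)-4-(2-methylbut-3-yn-2-yloxy)phenyl]-3-oxopropyl}phenyl pivalate | C#CC(C)(C)Oc1ccc(C(=O)CCc2ccc(OC(=O)C(C)(C)C)cc2)c(O)c1CC=C(C)C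
F4 | step 3 | tert-butyl 2-methylbut-3-en-2-yl carbonate | C=CC(C)(C)OC(=O)OC(C)(C)C
F5 | step 2 | 1-(2,4-dihydroxyphenyl)-3-(4-hydroxyphenyl)propan-1-one (davidigenin) | O=C(CCc1ccc(O)cc1)c1ccc(O)cc1O
F6 | step 2 | 1-[2-hydroxy-4-(2-methylbut-3-yn-2-yloxy)phenyl]-3-(4-hydroxyphenyl)propan-1-one | C#CC(C)(C)Oc1ccc(C(=O)CCc2ccc(O)cc2)c(O)c1
A1 | alternative 1 | 2,6-bis(3-methylbut-2-enyl)-3-(triisopropylsilyloxy)phenol | CC(C)=CCc1ccc(O[Si](C(C)C)(C(C)C)C(C)C)c(CC=C(C)C)c1O
A2 | alternative 1 | (E)-1-diazo-7-methylocta-3,6-dien-2-one | [N-]=[N+]=CC(=O)/C=C/CC=C(C)C
A3 | alternative 1 | triisopropyl(5-methylhex-4-en-1-ynyloxy)silane | CC(C)=CCC#CO[Si](C(C)C)(C(C)C)C(C)C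
A4 | alternative 2 | 3-[4-(tert-butyldimethylsilyloxy)phenyl]-1-[2,4-dihydroxy-3,5-bis(3-methylbut-2-enyl)phenyl]propan-1-one | CC(C)=CCc1cc(C(=O)CCc2ccc(O[Si](C)(C)C(C)(C)C)cc2)c(O)c(CC=C(C)C)c1O
A5 | alternative 2 | 1-methoxy-7-methyl-2-(3-methylbut-2-enyl)-1,3-bis(trimethylsilyloxy)octa-1,3,6-triene (double-bond geometry not defined) | COC(O[Si](C)(C)C)=C(CC=C(C)C)C(O[Si](C)(C)C)=CCC=C(C)C
A6 | alternative 2 | 5-[4-(tert-butyldimethylsilyloxy)phenyl]pent-1-yn-3-one | C#CC(=O)CCc1ccc(O[Si](C)(C)C(C)(C)C)cc1
A7 | alternative 3 | 1-[2,4-bis(methoxymethoxy)-3,5-bis(3-methylbut-2-enyl)phenyl]-3-[4-(methoxymethoxy)phenyl]propan-1-one | COCOc1ccc(CCC(=O)c2cc(CC=C(C)C)c(OCOC)c(CC=C(C)C)c2OCOC)cc1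
A8 | alternative 3 | 1-iodo-2,4-bis(methoxymethoxy)-3,5-bis(3-methylbut-2-enyl)benzene | COCOc1c(I)cc(CC=C(C)C)c(OCOC)c1CC=C(C)C
A9 | alternative 3 | 9-{2-[4-(methoxymethoxy)phenyl]ethyl}-9-borabicyclo[3.3.1]nonane | COCOc1ccc(CCB2C3CCCC2CCC3)cc1
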